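**Strategy.** Ring A bears three adjacent substituents: the aryloxy oxygen on C6, the ester carbon on C1 and a hydroxyl on C2. A 3-alkoxybenzyne leaves this pattern when a nucleophile adds meta and an electrophile ortho to the alkoxy group. The O–C6 and C1–carboxyl bonds are therefore disconnected together. In one operation the ring B phenoxide, 3-benzyloxy-5-methylbenzyne and CO2 should give the hindered diaryl ether acid. The precursors are an ortho-silylaryl triflate made from orcinol and 2-benzyloxy-6-bromo-4-methoxyphenol. The bromide of the phenol later joins a 2-bromo-3-arylindenone (rings C and D) by Suzuki coupling. One iodoorcinol feeds rings A and D, and one bromobenzaldehyde feeds rings B and C.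

Key step: step 9

Assumption: the target has no stereocentre and its hindered aryl–indenone axes are taken as freely equilibrating, so racemic intermediates are carried on as such.

Step 1
Reactants: 1 orcinol (5-methylbenzene-1,3-diol)
Product: 2 2-iodo-5-methylbenzene-1,3-diol
Conditions: I2 (1.05 equiv), NaHCO3 (1.1 equiv), H2O, 0 °C to rt
Reagents that add atoms: iodine, [I][I]
Why: Electrophilic aromatic iodination, which in bicarbonate-buffered water takes resorcinol and its 5-alkyl homologues at the carbon flanked by both hydroxyls.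

Step 2
Reactants: 2 2-iodo-5-methylbenzene-1,3-diol
Product: 3 1,3-bis(benzyloxy)-2-iodo-5-methylbenzene
Conditions: BnBr (2.3 equiv), K2CO3 (3 equiv), DMF, 50 °C
Reagents that add atoms: benzyl bromide, BrCc1ccccc1
Why: Double Williamson ether synthesis on both phenols, with the aryl iodide inert to carbonate.

Step 3
Reactants: 2 2-iodo-5-methylbenzene-1,3-diol
Product: 4 3-(benzyloxy)-2-iodo-5-methylphenol
Conditions: BnBr (1.0 equiv), K2CO3 (1.1 equiv), acetone, 50 °C
Reagents that add atoms: benzyl bromide, BrCc1ccccc1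
Why: Williamson ether synthesis on a diol with two equivalent hydroxyls, so only the degree of alkylation must be managed, recovered 2 being recycled and over-alkylated material being 3, which the route needs anyway.

Step 4
Reactants: 4 3-(benzyloxy)-2-iodo-5-methylphenol
Product: 7 3-(benzyloxy)-5-methyl-2-(trimethylsilyl)phenyl trifluoromethanesulfonate, via silyl ether 5 (not isolated), via lithium phenoxide 6 (not isolated)
Conditions: HN(SiMe3)2, THF, 65 °C, then evaporate; n-BuLi (1.05 equiv), THF, −78 °C; Tf2O (1.1 equiv), −78 to 0 °C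
Reagents that add atoms: hexamethyldisilazane, C[Si](C)(C)N[Si](C)(C)C; trifluoromethanesulfonic anhydride, O=S(=O)(OS(=O)(=O)C(F)(F)F)C(F)(F)F
Why: O-silylation, iodine–lithium exchange (far faster at −78 °C than benzylic deprotonation) and retro-Brook shift of silicon from oxygen to the lithiated carbon give 6, which is sulfonylated in the same flask, the standard one-pot entry to ortho-silylaryl triflates from ortho-halophenols.

Step 5
Reactants: 8 1-bromo-3,5-dimethoxybenzene
Product: 10 2-bromo-4,6-dimethoxybenzaldehyde, via iminium chloride 9 (not isolated)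
Conditions: POCl3 (2 equiv), DMF, 0 to 90 °C; then ice/H2O
Reagents that add atoms: N,N-dimethylformamide, CN(C)C=O; water, O
Why: Vilsmeier–Haack formylation, which on this arene prefers the C–H para to one methoxy group and next to bromine over the more crowded site between the two methoxy groups.

Step 6
Reactants: 10 2-bromo-4,6-dimethoxybenzaldehyde
Product: 11 2-bromo-6-hydroxy-4-methoxybenzaldehyde
Conditions: BCl3 (1.1 equiv), CH2Cl2, −78 to 0 °C; H2O work-up
Reagents that add atoms: none
Why: Chelation-controlled ether cleavage, in which BCl3 binds between the aldehyde oxygen and the ortho methoxy oxygen so that only that methyl group is lost and the para methoxy group stays.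

Step 7
Reactants: 11 2-bromo-6-hydroxy-4-methoxybenzaldehyde
Product: 12 2-(benzyloxy)-6-bromo-4-methoxybenzaldehyde
Conditions: BnBr (1.2 equiv), K2CO3 (1.5 equiv), DMF, 50 °C
Reagents that add atoms: benzyl bromide, BrCc1ccccc1
Why: Williamson ether synthesis on the only free phenol, with mild heating to overcome its hydrogen bond to the aldehyde.

Step 8
Reactants: 12 2-(benzyloxy)-6-bromo-4-methoxybenzaldehyde
Product: 14 2-(benzyloxy)-6-bromo-4-methoxyphenol, via aryl formate 13 (not isolated)
Conditions: mCPBA (1.3 equiv), CH2Cl2, 0 °C to rt; then K2CO3 (cat.), MeOH, rt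
Reagents that add atoms: 3-chloroperoxybenzoic acid, O=C(OO)c1cccc(Cl)c1
Why: Baeyer–Villiger oxidation in which the aryl group, carrying ortho and para oxygen donors, migrates in preference to hydrogen, and methanolysis of the formate frees the hydroxyl between OBn and Br without two catechol hydroxyls of similar acidity having to be told apart.

Step 9
Reactants: 14 2-(benzyloxy)-6-bromo-4-methoxyphenol; 7 3-(benzyloxy)-5-methyl-2-(trimethylsilyl)phenyl trifluoromethanesulfonate; 15 carbon dioxide
Product: 19 2-(benzyloxy)-6-[2-(benzyloxy)-6-bromo-4-methoxyphenoxy]-4-methylbenzoic acid, via potassium phenoxide 16 (not isolated), via aryne 17 (not isolated), via arylpotassium 18 (not isolated)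
Conditions: 14 (1.2 equiv), KH (1.2 equiv), THF, 0 °C; then CO2 (1 atm, dried), KF (3 equiv), 18-crown-6 (3 equiv), slow addition of 7 (1.0 equiv), 0 °C to rt; 1 M HCl work-up
Reagents that add atoms: carbon dioxide (compound 15), O=C=O
Why: Proposed new method: fluoride strips silicon from 7 and triflate leaves to give aryne 17, phenoxide 16 adds to the aryne carbon meta to the benzyloxy group (the future C6 of ring A), and the aryl anion 18 left at C1 is carboxylated by dissolved CO2, so the O–C6 and C1–carboxyl bonds form in one flask. The closest known reaction types are the fluoride-induced O-arylation of phenols by ortho-silylaryl triflates and the three-component coupling of arynes, amines and CO2 to anthranilic acids, in which an oxygen nucleophile has not yet been used. No ring is closed and no stereocentre is created. The regioselectivity needed comes from the benzyloxy group beside the triple bond, which distorts the aryne so that the remote carbon is the more electrophilic one and stabilises the developing charge next to itself by induction, and the bulk of 16 points the same way. Carboxylation should win over protonation because every acidic proton is removed first (KH with loss of H2, no free phenol, no amine, THF instead of acetonitrile), the solution is saturated with CO2 and 7 is fed slowly. Reversible binding of CO2 to the hindered phenoxide only lowers its concentration, and the acid is separable from any neutral diaryl ether by base extraction.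

Step 10
Reactants: 19 2-(benzyloxy)-6-[2-(benzyloxy)-6-bromo-4-methoxyphenoxy]-4-methylbenzoic acid
Product: 20 methyl 2-(benzyloxy)-6-[2-(benzyloxy)-6-bromo-4-methoxyphenoxy]-4-methylbenzoate
Conditions: MeI (1.5 equiv), K2CO3 (1.5 equiv), DMF, rt
Reagents that add atoms: iodomethane, CI
Why: SN2 O-alkylation of the carboxylate, which avoids any attack at the carbonyl carbon shielded by two ortho substituents.

Step 11
Reactants: 20 methyl 2-(benzyloxy)-6-[2-(benzyloxy)-6-bromo-4-methoxyphenoxy]-4-methylbenzoate
Product: 21 methyl 2-(benzyloxy)-6-[2-(benzyloxy)-4-methoxy-6-(4,4,5,5-tetramethyl-1,3,2-dioxaborolan-2-yl)phenoxy]-4-methylbenzoate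
Conditions: B2pin2 (1.3 equiv), Pd(dppf)Cl2 (5 mol %), KOAc (3 equiv), 1,4-dioxane, 90 °C
Reagents that add atoms: bis(pinacolato)diboron, CC1(C)OB(OC1(C)C)B1OC(C)(C)C(C)(C)O1
Why: Miyaura borylation of the only aryl halide present, whose carbon has just one ortho substituent, under acetate conditions that leave ester and benzyl ethers alone.

Step 12
Reactants: 3 1,3-bis(benzyloxy)-2-iodo-5-methylbenzene; 12 2-(benzyloxy)-6-bromo-4-methoxybenzaldehyde
Product: 23 [2-(benzyloxy)-6-bromo-4-methoxyphenyl][2,6-bis(benzyloxy)-4-methylphenyl]methanol (racemic), via aryllithium 22 (not isolated)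
Conditions: 3, n-BuLi (1.05 equiv), THF, −78 °C; then 12, −78 to 0 °C; H2O
Reagents that add atoms: none
Why: Iodine–lithium exchange followed by 1,2-addition of the aryllithium to the aldehyde, which is faster than exchange with the aryl bromide of 12, giving a racemic carbinol centre that is ionised in the next step.

Step 13
Reactants: 23 [2-(benzyloxy)-6-bromo-4-methoxyphenyl][2,6-bis(benzyloxy)-4-methylphenyl]methanol
Product: 25 methyl 3-[2-(benzyloxy)-6-bromo-4-methoxyphenyl]-3-[2,6-bis(benzyloxy)-4-methylphenyl]propanoate (racemic), via benzhydryl cation 24 (not isolated)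
Conditions: CH2=C(OMe)OSiMe2t-Bu (2.5 equiv), Sc(OTf)3 (5 mol %), CH2Cl2, −40 to 0 °C
Reagents that add atoms: 1-(tert-butyldimethylsilyloxy)-1-methoxyethene, C=C(OC)O[Si](C)(C)C(C)(C)C
Why: SN1 alkylation of a silyl ketene acetal (Mukaiyama type), in which four ortho or para oxygen donors make ionisation to 24 easy and the slim CH2 terminus of the nucleophile captures the cation, the new centre being formed racemic.

Step 14
Reactants: 25 methyl 3-[2-(benzyloxy)-6-bromo-4-methoxyphenyl]-3-[2,6-bis(benzyloxy)-4-methylphenyl]propanoate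
Product: 27 4-(benzyloxy)-3-[2,6-bis(benzyloxy)-4-methylphenyl]-6-methoxy-2,3-dihydro-1H-inden-1-one (racemic), via aryllithium 26 (not isolated)
Conditions: n-BuLi (1.05 equiv), THF, −95 °C, then to −40 °C; H2O
Reagents that add atoms: none
Why: Parham cyclisation, in which bromine–lithium exchange outruns attack of n-BuLi on the ester at −95 °C and the aryllithium acylates itself on the tethered ester by 5-exo-trig closure, placing the carbonyl on the ring C carbon meta to both oxygens, a site a Friedel–Crafts closure could not reach.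

Step 15
Reactants: 27 4-(benzyloxy)-3-[2,6-bis(benzyloxy)-4-methylphenyl]-6-methoxy-2,3-dihydro-1H-inden-1-one
Product: 29 4-(benzyloxy)-3-[2,6-bis(benzyloxy)-4-methylphenyl]-2-bromo-6-methoxy-2,3-dihydro-1H-inden-1-one (racemic; mainly trans), via lithium enolate 28 (not isolated)
Conditions: LiN(SiMe3)2 (1.1 equiv), THF, −78 °C; NBS (1.05 equiv), −78 °C; H2O
Reagents that add atoms: N-bromosuccinimide, O=C1CCC(=O)N1Br
Why: Enolate α-bromination, in which the preformed enolate consumes NBS at −78 °C far faster than the alkoxyarenes can, bromine entering C2 mainly trans to the C3 aryl group, a relationship without consequence because both centres are erased in step 16.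

Step 16
Reactants: 29 4-(benzyloxy)-3-[2,6-bis(benzyloxy)-4-methylphenyl]-2-bromo-6-methoxy-2,3-dihydro-1H-inden-1-one
Product: 30 4-(benzyloxy)-3-[2,6-bis(benzyloxy)-4-methylphenyl]-2-bromo-6-methoxy-1H-inden-1-one
Conditions: DDQ (1.5 equiv), 1,4-dioxane, 90 °C
Reagents that add atoms: none
Why: DDQ dehydrogenation, in which hydride leaves from C3–H (doubly benzylic and ortho or para to the oxygen donors of rings C and D) and the acidic C2 proton follows, giving the bromoenone without electrophilic bromine ever meeting the electron-rich rings.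

Step 17
Reactants: 21 methyl 2-(benzyloxy)-6-[2-(benzyloxy)-4-methoxy-6-(4,4,5,5-tetramethyl-1,3,2-dioxaborolan-2-yl)phenoxy]-4-methylbenzoate; 30 4-(benzyloxy)-3-[2,6-bis(benzyloxy)-4-methylphenyl]-2-bromo-6-methoxy-1H-inden-1-one
Product: 31 methyl 2-(benzyloxy)-6-(2-(benzyloxy)-6-{4-(benzyloxy)-3-[2,6-bis(benzyloxy)-4-methylphenyl]-6-methoxy-1-oxo-1H-inden-2-yl}-4-methoxyphenoxy)-4-methylbenzoate
Conditions: Pd(OAc)2 (5 mol %), SPhos (10 mol %), K3PO4 (3 equiv), toluene/H2O (10:1), 80 °C
Reagents that add atoms: none
Why: Suzuki–Miyaura coupling, in which the C2–Br bond of a 2-bromo-3-arylindenone is an activated α-bromoenone that adds readily to zerovalent palladium, boronate 21 has a single ortho substituent, and the bulky electron-rich ligand suits congested partners.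

Step 18
Reactants: 31 methyl 2-(benzyloxy)-6-(2-(benzyloxy)-6-{4-(benzyloxy)-3-[2,6-bis(benzyloxy)-4-methylphenyl]-6-methoxy-1-oxo-1H-inden-2-yl}-4-methoxyphenoxy)-4-methylbenzoate
Product: 32 Ascomindone B
Conditions: BCl3 (10 equiv), C6HMe5 (15 equiv), CH2Cl2, −78 °C; H2O work-up
Reagents that add atoms: none
Why: Lewis-acid debenzylation with a cation scavenger, in which BCl3 at −78 °C cleaves the five aryl benzyl ethers but not the aryl methyl ethers, the methyl ester or the enone, and pentamethylbenzene traps the benzyl cations before they can alkylate the liberated resorcinol-type rings.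

**Compound list**

1 | orcinol (5-methylbenzene-1,3-diol) | Cc1cc(O)cc(O)c1 | starting material
2 | 2-iodo-5-methylbenzene-1,3-diol | Ic1c(O)cc(C)cc1O | intermediate
3 | 1,3-bis(benzyloxy)-2-iodo-5-methylbenzene | Ic1c(OCc2ccccc2)cc(C)cc1OCc1ccccc1 | intermediate
4 | 3-(benzyloxy)-2-iodo-5-methylphenol | Ic1c(O)cc(C)cc1OCc1ccccc1 | intermediate
5 | [3-(benzyloxy)-2-iodo-5-methylphenoxy]trimethylsilane | Ic1c(O[Si](C)(C)C)cc(C)cc1OCc1ccccc1 | intermediate
6 | lithium 3-(benzyloxy)-5-methyl-2-(trimethylsilyl)phenoxide | [Li+].Cc1cc(OCc2ccccc2)c([Si](C)(C)C)c([O-])c1 | intermediate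
7 | 3-(benzyloxy)-5-methyl-2-(trimethylsilyl)phenyl trifluoromethanesulfonate | Cc1cc(OCc2ccccc2)c([Si](C)(C)C)c(OS(=O)(=O)C(F)(F)F)c1 | intermediate
8 | 1-bromo-3,5-dimethoxybenzene | COc1cc(Br)cc(OC)c1 | starting material
9 | (2-bromo-4,6-dimethoxybenzylidene)dimethyliminium chloride | [Cl-].C[N+](C)=Cc1c(Br)cc(OC)cc1OC | intermediate
10 | 2-bromo-4,6-dimethoxybenzaldehyde | O=Cc1c(Br)cc(OC)cc1OC | intermediate
11 | 2-bromo-6-hydroxy-4-methoxybenzaldehyde | O=Cc1c(O)cc(OC)cc1Br | intermediate
12 | 2-(benzyloxy)-6-bromo-4-methoxybenzaldehyde | O=Cc1c(Br)cc(OC)cc1OCc1ccccc1 | intermediate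
13 | 2-(benzyloxy)-6-bromo-4-methoxyphenyl formate | O=COc1c(Br)cc(OC)cc1OCc1ccccc1 | intermediate
14 | 2-(benzyloxy)-6-bromo-4-methoxyphenol | Oc1c(OCc2ccccc2)cc(OC)cc1Br | intermediate
15 | carbon dioxide | O=C=O | starting material
16 | potassium 2-(benzyloxy)-6-bromo-4-methoxyphenoxide | [K+].[O-]c1c(OCc2ccccc2)cc(OC)cc1Br | intermediate
17 | 3-(benzyloxy)-5-methylbenzyne | CC1=CC#CC(OCc2ccccc2)=C1 | intermediate
18 | potassium 2-(benzyloxy)-6-[2-(benzyloxy)-6-bromo-4-methoxyphenoxy]-4-methylphenide | [K+].Cc1cc(OCc2ccccc2)[c-]c(Oc2c(OCc3ccccc3)cc(OC)cc2Br)c1 | intermediate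
19 | 2-(benzyloxy)-6-[2-(benzyloxy)-6-bromo-4-methoxyphenoxy]-4-methylbenzoic acid | OC(=O)c1c(OCc2ccccc2)cc(C)cc1Oc1c(OCc2ccccc2)cc(OC)cc1Br | intermediate
20 | methyl 2-(benzyloxy)-6-[2-(benzyloxy)-6-bromo-4-methoxyphenoxy]-4-methylbenzoate | COC(=O)c1c(OCc2ccccc2)cc(C)cc1Oc1c(OCc2ccccc2)cc(OC)cc1Br | intermediate
21 | methyl 2-(benzyloxy)-6-[2-(benzyloxy)-4-methoxy-6-(4,4,5,5-tetramethyl-1,3,2-dioxaborolan-2-yl)phenoxy]-4-methylbenzoate | COC(=O)c1c(OCc2ccccc2)cc(C)cc1Oc1c(OCc2ccccc2)cc(OC)cc1B1OC(C)(C)C(C)(C)O1 | intermediate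
22 | [2,6-bis(benzyloxy)-4-methylphenyl]lithium | [Li]c1c(OCc2ccccc2)cc(C)cc1OCc1ccccc1 | intermediate
23 | [2-(benzyloxy)-6-bromo-4-methoxyphenyl][2,6-bis(benzyloxy)-4-methylphenyl]methanol, racemic | COc1cc(Br)c(C(O)c2c(OCc3ccccc3)cc(C)cc2OCc2ccccc2)c(OCc2ccccc2)c1 | intermediate
24 | [2-(benzyloxy)-6-bromo-4-methoxyphenyl][2,6-bis(benzyloxy)-4-methylphenyl]methylium | COc1cc(Br)c([CH+]c2c(OCc3ccccc3)cc(C)cc2OCc2ccccc2)c(OCc2ccccc2)c1 | intermediate
25 | methyl 3-[2-(benzyloxy)-6-bromo-4-methoxyphenyl]-3-[2,6-bis(benzyloxy)-4-methylphenyl]propanoate, racemic | COC(=O)CC(c1c(Br)cc(OC)cc1OCc1ccccc1)c1c(OCc2ccccc2)cc(C)cc1OCc1ccccc1 | intermediate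
26 | aryllithium from 25 (lithium in place of bromine) | [Li]c1cc(OC)cc(OCc2ccccc2)c1C(CC(=O)OC)c1c(OCc2ccccc2)cc(C)cc1OCc1ccccc1 | intermediate
27 | 4-(benzyloxy)-3-[2,6-bis(benzyloxy)-4-methylphenyl]-6-methoxy-2,3-dihydro-1H-inden-1-one, racemic | O=C1CC(c2c(OCc3ccccc3)cc(C)cc2OCc2ccccc2)c2c(OCc3ccccc3)cc(OC)cc21 | intermediate
28 | lithium enolate of 27 | [Li+].[O-]C1=CC(c2c(OCc3ccccc3)cc(C)cc2OCc2ccccc2)c2c(OCc3ccccc3)cc(OC)cc21 | intermediate
29 | 4-(benzyloxy)-3-[2,6-bis(benzyloxy)-4-methylphenyl]-2-bromo-6-methoxy-2,3-dihydro-1H-inden-1-one, racemic, mainly trans, configuration not carried on | O=C1C(Br)C(c2c(OCc3ccccc3)cc(C)cc2OCc2ccccc2)c2c(OCc3ccccc3)cc(OC)cc21 | intermediate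
30 | 4-(benzyloxy)-3-[2,6-bis(benzyloxy)-4-methylphenyl]-2-bromo-6-methoxy-1H-inden-1-one | O=C1C(Br)=C(c2c(OCc3ccccc3)cc(C)cc2OCc2ccccc2)c2c(OCc3ccccc3)cc(OC)cc21 | intermediate
31 | penta-O-benzyl ascomindone B (full name in step 17) | COC(=O)c1c(OCc2ccccc2)cc(C)cc1Oc1c(OCc2ccccc2)cc(OC)cc1C1=C(c2c(OCc3ccccc3)cc(C)cc2OCc2ccccc2)c2c(OCc3ccccc3)cc(OC)cc2C1=O | intermediate
32 | Ascomindone B | COC(=O)c1c(O)cc(C)cc1Oc1c(O)cc(OC)cc1C1=C(c2c(O)cc(C)cc2O)c2c(O)cc(OC)cc2C1=O | target

**Step count.** Total: 18 steps. Longest linear sequence: 10 steps from 8 (steps 5, 6, 7, 12, 13, 14, 15, 16, 17, 18).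

**Steps most likely to fail**

Step 9 (proposed method). Three processes could defeat it:
- proton capture by the aryl anion before it meets CO2;
- parking of the phenoxide as its carbonate;
- consumption of aryne by the carboxylate already formed.

The fallback uses known reactions only, sets out from 7 and 14, and comes back at 20. Aryne 17 is released from 7 with CsF in MeCN in the presence of I2 and is trapped by insertion into the I–I bond as 1-(benzyloxy)-2,3-diiodo-5-methylbenzene F1. i-PrMgCl in THF at −78 °C exchanges the iodine flanked by the benzyloxy group and the second iodine, where the adjacent oxygen stabilises the metal, to give [2-(benzyloxy)-6-iodo-4-methylphenyl]magnesium chloride F2. This reagent is kept cold so that it does not collapse to the aryne. Methyl chloroformate then gives methyl 2-(benzyloxy)-6-iodo-4-methylbenzoate F3. An Ullmann ether coupling of F3 with 14 (CuI, picolinic acid, K3PO4, DMSO, 90 °C) should deliver 20, because the iodide ortho to the ester reacts ahead of the bromide of 14.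

Step 16. Hydride abstraction at the shielded C3–H may be too slow, so that thermal loss of HBr or oxidation at benzylic ether positions takes over. The fallback sets out from 29 and comes back at 30, and it replaces oxidation by halogenation and elimination. A second deprotonation and bromination (LiN(SiMe3)2, then NBS, THF, −78 °C) should give 4-(benzyloxy)-3-[2,6-bis(benzyloxy)-4-methylphenyl]-2,2-dibromo-6-methoxy-2,3-dihydro-1H-inden-1-one F4. DBU in toluene then removes HBr by E2 elimination across C2–C3.

Step 17. Transmetalation at the congested C2 position may be slow, with protodeboronation of the boronate and reductive loss of bromine from the indenone competing. The fallback sets out from 27 and 20 and comes back at 31, so it needs neither step 11 nor steps 15 and 16. Palladium-catalysed ketone α-arylation (Pd2(dba)3, P(t-Bu)3, NaOt-Bu, toluene, 80 °C) joins C2 of the indanone enolate to the ring B carbon that bears bromine. It should give the trans-2,3-diarylindan-1-one F5, which DDQ in dioxane dehydrogenates to 31.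

**Further compounds**

F1 | step 9 | 1-(benzyloxy)-2,3-diiodo-5-methylbenzene | Ic1cc(C)cc(OCc2ccccc2)c1I
F2 | step 9 | [2-(benzyloxy)-6-iodo-4-methylphenyl]magnesium chloride | Ic1cc(C)cc(OCc2ccccc2)c1[Mg]Cl
F3 | step 9 | methyl 2-(benzyloxy)-6-iodo-4-methylbenzoate | COC(=O)c1c(OCc2ccccc2)cc(C)cc1I
F4 | step 16 | 4-(benzyloxy)-3-[2,6-bis(benzyloxy)-4-methylphenyl]-2,2-dibromo-6-methoxy-2,3-dihydro-1H-inden-1-one | O=C1C(Br)(Br)C(c2c(OCc3ccccc3)cc(C)cc2OCc2ccccc2)c2c(OCc3ccccc3)cc(OC)cc21
F5 | step 17 | methyl 2-(benzyloxy)-6-(2-(benzyloxy)-6-{4-(benzyloxy)-3-[2,6-bis(benzyloxy)-4-methylphenyl]-6-methoxy-1-oxo-2,3-dihydro-1H-inden-2-yl}-4-methoxyphenoxy)-4-methylbenzoate, racemic trans | COC(=O)c1c(OCc2ccccc2)cc(C)cc1Oc1c(OCc2ccccc2)cc(OC)cc1C1C(c2c(OCc3ccccc3)cc(C)cc2OCc2ccccc2)c2c(OCc3ccccc3)cc(OC)cc2C1=O
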